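The product here is a mixture of two mirror images, and the question is the excess of one over the other, so I look for what stays constant in that mixture.

| setting | Sunday's | Friday's | delta | beta |
|---|---|---|---|---|
| left-handed substrate | 0.20 M | 0.20 M | 0.20 M | 0.20 M |
| right-handed substrate | 0.20 M | 0.20 M | 0.20 M | 0.20 M |
| solid reagent | 3.2 equiv | 5.4 equiv | 2.20 equiv | 4.40 equiv |
| free catalyst | 1 mol% | 1 mol% | 1 mol% | 1 mol% |
| precatalyst | 1.1 mol% | 1.1 mol% | 1.1 mol% | 1.1 mol% |
| remark | run made earlier | run made earlier |  |  |
| time |  |  | 20 min | 20 min |

| run | time / min | left-handed product / % | right-handed product / % |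
|---|---|---|---|
| Sunday's | 5.00 | 19.8 | 8.4 |
| Sunday's | 10.0 | 33.8 | 13.4 |
| Sunday's | 15.0 | 43.6 | 16.9 |
| Sunday's | 20.0 | 50.2 | 18.6 |
| Friday's | 5.00 | 20.6 | 7.5 |
| Friday's | 10.0 | 33.4 | 12.5 |
| Friday's | 15.0 | 42.9 | 16.0 |
| Friday's | 20.0 | 50.0 | 20.3 |

(each reading ± 0.5 percentage points)

- free catalyst is single-handed; left-handed substrate and right-handed substrate are mirror images of each other, charged as a racemate, each of them at the stated concentration
- given per volume of solution although it is solid: solid reagent
- at the start none of the solid reagent is in solution
- an excess is the difference of the two amounts in percent of their sum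
- an excess is below zero if the other one leads

* which of the two ends with the higher excess of left-handed product over right-handed product in the product ("neither" if they lie within 2 percentage points) (delta / beta / neither)
* excess of left-handed product over right-handed product in the product at the end, delta
* excess of left-handed product over right-handed product in the product at the end, beta

With both runs summed, the ratio of left-handed to right-handed product reads 2.54 at 5.00 min and 2.58 at 20.0 min. Over all its readings, Sunday's run with 3.2 equiv of solid reagent gives 2.57, and Friday's with 5.4 equiv gives 2.61. These ratios lie within 0.0700 of each other, so I freeze the ratio at s = 2.59, pooled from all the readings, and call s the selectivity factor. The excess is then s less one, divided by s plus one, which is 44.3%. Delta and beta differ in the solid reagent, 2.20 equiv against 4.40 equiv, so I expect this excess in both. If each product takes one equivalent of solid reagent, Sunday's products at 20.0 min took 1.38 equiv, less than delta's charge.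

The forecast says neither, with 44% for delta and 44% for beta, holding that “the amount of solid does not control the rate”. The simulation gives 44.4% for delta and 44.4% for beta, so the answer is neither.

    partner + free catalyst + left-handed substrate → free catalyst + left-handed product (k = 29.0 L² mol⁻² s⁻¹)
    partner + free catalyst + right-handed substrate → free catalyst + right-handed product (k = 11.0 L² mol⁻² s⁻¹)
    left-handed substrate + racemization catalyst ⇌ right-handed substrate + racemization catalyst, rate k3*[racemization catalyst]*[left-handed substrate] forward; the back reaction follows from the equilibrium constant (k = 25.0 L mol⁻¹ s⁻¹)
    partner + precatalyst → racemization catalyst + spent reagent (k = 0.0780 L mol⁻¹ s⁻¹)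
    free catalyst ⇌ dormant form (K = 1.80, k = 0.0140 s⁻¹)
    solid reagent ⇌ partner, rate k6*(cs6 - [partner]) while solid is left; crystals form when [partner] > cs6 (solubility = 0.0670 M, k = 0.190 s⁻¹)

In delta at 20.0 min, the right-handed product stands at 19.3%, and multiplying by s gives 50.0% of left-handed product, where the flask holds 50.2%. In the neighbouring flask, delta is run with 0.25 mol% of free catalyst instead of 1 mol%. Its right-handed product at 20.0 min is 7.17%, so s calls for 18.6% of left-handed product and an excess of 44.3%. That flask holds 18.8% of left-handed product, with 37.0% of right-handed substrate still present, and its excess is 44.9%.

(All runs were generated by integration for substances that don't exist; noise was put on by code.)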